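## Retrosynthetic overview

- **Locants.** Ring A is the aryl ketone/ether ring. Rings B and D are the naphthalene core, numbered as a 1,3,6,8-tetraoxygenated naphthalene (ring D: O1, O3, C4; ring B: C5, O6, O8; C4 and C5 are peri across C4a). Ring C is C4-C4a-C5-Ca-Cb-Cc, with Ca = CH(CH3), Cb = CH and Cc = C(ring E). Cd is the CH(CH3) of the chain, and ring E is the pendant resorcinol.
- **Enabling feature.** Ca sits on C5, which is para to O8 in ring B, so Ca can become an electrophile (para-quinone methide C8=O/C5=Ca). The peri carbon C4 of ring D is para to O1 and ortho to O3, so it is a strong arene nucleophile. Ca(+)/C4(-) is therefore a built-in 1,4-acceptor/donor pair that matches the donor/acceptor pair Cb(-)/Cc(+) of an aryl ketone enol silane. O1 lets the product settle as the Cc=C4 quinone methide of the target.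
- **Key disconnection.** Ca-Cb and Cc=C4 are cut together (formal (4+2) peri-annulation). This opens ring C and the ten-membered ring at once and leads back to an open diaryl ether carrying a beta-silyl quinol (latent quinone methide) and a Z silyl enol ether. Ca and Cb are relayed from the single bought stereocentre Cd.
- **Precursor.** The quinol comes from 1,2-addition of an alpha-silyl Grignard reagent to a 2-aryloxy-1,4-naphthoquinone, and the diaryl ether from addition-elimination on a chloronaphthoquinone. Ring D comes from Diels-Alder/aromatisation of an open-chain vinylketene acetal on 2,5-dichlorobenzoquinone (ring B). The chain comes from (R)-methyl hydrogen 3-methylglutarate by two aryl-metal acylations.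
- **Ring order.** Ring B is bought, ring D is annulated, and rings A and E are bought and attached. The ten-membered ring and ring C then close in one operation, and global O-demethylation ends the route.

Key step: step 9

Assumption: the target is taken as the drawn tautomer (a double bond at Cb would be a strained bridgehead alkene of the ten-membered ring), half ester 6 is bought enantiopure, and quinol 20 is used as a mixture of isomers at C5 and Ca, both of which are erased in step 9.

## Route

**Step 1**
Reactants: 1 methyl (E)-3-methoxybut-2-enoate
Product: 2 1,3-dimethoxy-1-(trimethylsilyloxy)buta-1,3-diene (Brassard diene)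
Conditions: LDA, THF, -78 °C; Me3SiCl, -78 °C to rt
Reagents that add atoms: chlorotrimethylsilane C[Si](C)(C)Cl
Why: Gamma-deprotonation of the beta-methoxy enoate with LDA and O-silylation of the extended enolate is the standard synthesis of vinylketene silyl acetals.

**Step 2**
Reactants: 2 Brassard diene; 3 2,5-dichloro-1,4-benzoquinone
Product: 5 2-chloro-5-hydroxy-7-methoxy-1,4-naphthoquinone, via Diels-Alder adduct 4 (not isolated)
Conditions: CH2Cl2, -40 °C to rt; then wet silica gel, rt
Reagents that add atoms: none
Why: Diels-Alder reaction of a vinylketene acetal with a haloquinone followed by loss of HCl and methanol (aromatisation) should be regiospecific, since the nucleophilic CH2 terminus of 2 bonds to the unsubstituted carbon next to C-Cl, which places the new OH peri to the carbonyl remote from the surviving chlorine.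

**Step 3**
Reactants: 6 (3R)-5-methoxy-3-methyl-5-oxopentanoic acid; 7 1,3-dimethoxybenzene
Product: 11 methyl (3R)-5-(2,6-dimethoxyphenyl)-3-methyl-5-oxopentanoate, via acid chloride 8 (not isolated), via aryllithium 9 (not isolated), via arylzinc chloride 10 (not isolated)
Conditions: (a) 6, (COCl)2, cat. DMF, CH2Cl2, 0 °C to rt, concentrate; (b) 7, n-BuLi, THF, 0 °C to rt, then ZnCl2, 0 °C; (c) 8 added to 10, Pd(PPh3)4 (3 mol %), THF, 0 °C to rt
Reagents that add atoms: none
Why: Directed ortho-lithiation of 7 between its two methoxy groups, transmetalation to zinc and Negishi-type acylation by the acid chloride should give the ketone without attack on the methyl ester, and the stereocentre, beta to both carbonyl groups, is not touched.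

**Step 4**
Reactants: 11 keto ester
Product: 12 methyl (3S,4Z)-5-(tert-butyldimethylsilyloxy)-5-(2,6-dimethoxyphenyl)-3-methylpent-4-enoate
Conditions: TBSOTf (1.2 equiv), Et3N, CH2Cl2, 0 °C
Reagents that add atoms: tert-butyldimethylsilyl trifluoromethanesulfonate CC(C)(C)[Si](C)(C)OS(=O)(=O)C(F)(F)F
Why: Soft enolisation (silyl triflate and tertiary amine) silylates only the ketone, which can enolise to one side only, and should give the Z enol silane because the alkyl branch avoids the twisted 2,6-dimethoxyphenyl group.

**Step 5**
Reactants: 12 enol silane ester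
Product: 13 (3S,4Z)-5-(tert-butyldimethylsilyloxy)-5-(2,6-dimethoxyphenyl)-N-methoxy-N,3-dimethylpent-4-enamide
Conditions: MeNH(OMe)·HCl, i-PrMgCl (3 equiv), THF, -20 °C; H2O
Reagents that add atoms: N,O-dimethylhydroxylamine hydrochloride CNOC.Cl
Why: Aminolysis of the methyl ester by the chloromagnesium amide of N,O-dimethylhydroxylamine is the standard direct Weinreb amide synthesis and leaves the silyl enol ether alone.

**Step 6**
Reactants: 13 Weinreb amide; 14 2-bromo-3-methoxyphenol
Product: 16 (3S,4Z)-5-(tert-butyldimethylsilyloxy)-5-(2,6-dimethoxyphenyl)-1-(2-hydroxy-6-methoxyphenyl)-3-methylpent-4-en-1-one, via dilithio phenoxide 15 (not isolated)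
Conditions: 14, n-BuLi (2.1 equiv), THF, -78 °C; then 13, -78 to 0 °C; H2O (pH 7)
Reagents that add atoms: none
Why: Deprotonation and bromine-lithium exchange give the ortho-lithiated phenoxide 15, whose addition to the Weinreb amide stops at the chelated tetrahedral intermediate (Weinreb ketone synthesis), so the free ortho-hydroxyaryl ketone appears on work-up without a protecting group.

**Step 7**
Reactants: 16 ring A phenol; 5 chloronaphthoquinone
Product: 17 2-aryloxy-5-hydroxy-7-methoxy-1,4-naphthoquinone (aryl = ring A of 16, bound through its former OH)
Conditions: K2CO3 (2.5 equiv), DMF, 0 °C to rt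
Reagents that add atoms: none
Why: Addition-elimination of the phenoxide at the chlorine-bearing quinone carbon (vinylogous acyl substitution, as in the conversion of halojuglones into alkoxyjuglones) should give the diaryl ether, because attack at the neighbouring CH is reversible for an oxygen nucleophile whereas ipso attack expels chloride for good.

**Step 8**
Reactants: 17 aryloxyquinone; 18 (1-chloroethyl)trimethylsilane (racemic)
Product: 20 beta-hydroxysilane quinol (C5 bears OH and CH(CH3)SiMe3; mixture at C5 and Ca; Cd S; Z enol silane), via Grignard reagent 19 (not isolated)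
Conditions: 18, Mg, THF, reflux; then 17, LaCl3·2LiCl (0.3 equiv), 19 (3 equiv), THF, -78 °C; pH 7 buffer; no acidic silica
Reagents that add atoms: none
Why: 1,2-Addition of an alpha-silyl Grignard reagent to a quinone carbonyl (quinol synthesis, first half of a Peterson olefination) should occur at C5=O only, since C8=O is a vinylogous ester of the aryloxy group, is conjugated with O1 and O3 and is held in the magnesium peri-phenoxide chelate, and the chain ketone is shielded by two ortho substituents; the two new stereocentres form as a mixture and are erased in step 9.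

**Step 9**
Reactants: 20 beta-hydroxysilane quinol
Product: 23 tetra-O-methyl ether of the target (Cd S; Ca R; Cb R), via para-quinone methide 21 (not isolated), via tertiary silyl ether 22 (not isolated)
Conditions: Tf2NH (10 mol %), CH2Cl2, 1 mM (syringe-pump addition of 20), -78 °C to rt; aq. NaHCO3
Reagents that add atoms: none
Why: Proposed new method: catalytic Tf2NH (and the silyl triflimides it forms) triggers acid Peterson elimination of Me3SiOH from 20 to para-quinone methide 21, whose O-protonated or O-silylated form is a cation at Ca stabilised by O8, O6 and, through the naphthalene, O1 and O3; the enol-silane carbon Cb adds to Ca (Mukaiyama-type 1,6-addition), the silyloxocarbenium ion at Cc is taken by the peri carbon C4 to give 22, and ionisation of the doubly benzylic OTBS group with loss of the O1 proton leaves the Cc=C4 quinone methide of 23. The closest known reaction types are the Peterson olefination, Lewis-acid-initiated cyclisations and formal cycloadditions of para-quinone methides or benzylic cations with silyl enol ethers and styrenes, and Friedel-Crafts cyclodehydration of aryl ketones; new is their union in a formal (4+2) peri-annulation that also closes a medium ring. The ten-membered ring closes first, 10-endo-trig at the C5=Ca bond, helped by the ortho,ortho' diaryl ether that holds Ca near the chain and by high dilution, and ring C then closes 6-exo-trig at the oxocarbenium carbon. Cb is set by allylic 1,3-strain in the Z enol silane: the C-H bond of the bought stereocentre Cd eclipses the double bond, the tether lies on the attacked face and the Cd methyl group on the other. Ca is set because the E and Z forms of 21 interconvert through the cation and only the rotamer that turns H rather than CH3 into the forming ring can cyclise, which leaves the Ca methyl group anti to the chain on ring C (trans-diaxial with the Cb-Cd bond), the only arrangement from which Cc can reach C4. Chemoselectivity rests on the enol silane being the only strong pi-nucleophile (the ring A ketone stays a ketone, so its alpha-carbon and an eight-membered ring do not compete), on the ortho position C6 being blocked so that closure can only go peri, and on C4 being the most activated free arene carbon within reach.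

**Step 10**
Reactants: 23 tetra-O-methyl ether
Product: 24 target CNP0225737.1
Conditions: BBr3 (12 equiv), CH2Cl2, -78 °C to rt; H2O
Reagents that add atoms: none
Why: Boron tribromide ether cleavage removes the chelated ring A methyl ether and the vinylogous ester methyl group fast and the two ring E methyl ethers on warming, and the stereocentres should hold because Cd and Ca carry no acidic hydrogen and enolisation towards Cb would place a double bond at a bridgehead of the ten-membered ring.

## Compound list

1 | methyl (E)-3-methoxybut-2-enoate | CO/C(C)=C/C(=O)OC | starting material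
2 | 1,3-dimethoxy-1-(trimethylsilyloxy)buta-1,3-diene | C=C(OC)C=C(OC)O[Si](C)(C)C | intermediate
3 | 2,5-dichloro-1,4-benzoquinone | O=C1C=C(Cl)C(=O)C=C1Cl | starting material
4 | 2,4a-dichloro-5,7-dimethoxy-5-(trimethylsilyloxy)-4a,5,8,8a-tetrahydronaphthalene-1,4-dione | O=C1C(Cl)=CC(=O)C2(Cl)C1CC(OC)=CC2(OC)O[Si](C)(C)C | intermediate
5 | 2-chloro-5-hydroxy-7-methoxy-1,4-naphthoquinone | O=C1C(Cl)=CC(=O)c2c(O)cc(OC)cc12 | intermediate
6 | (3R)-5-methoxy-3-methyl-5-oxopentanoic acid | C[C@H](CC(=O)O)CC(=O)OC | starting material
7 | 1,3-dimethoxybenzene | COc1cccc(OC)c1 | starting material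
8 | methyl (3S)-5-chloro-3-methyl-5-oxopentanoate | C[C@H](CC(=O)Cl)CC(=O)OC | intermediate
9 | 2,6-dimethoxyphenyllithium | [Li]c1c(OC)cccc1OC | intermediate
10 | (2,6-dimethoxyphenyl)zinc chloride | Cl[Zn]c1c(OC)cccc1OC | intermediate
11 | methyl (3R)-5-(2,6-dimethoxyphenyl)-3-methyl-5-oxopentanoate | C[C@H](CC(=O)c1c(OC)cccc1OC)CC(=O)OC | intermediate
12 | methyl (3S,4Z)-5-(tert-butyldimethylsilyloxy)-5-(2,6-dimethoxyphenyl)-3-methylpent-4-enoate | C[C@H](/C=C(\O[Si](C)(C)C(C)(C)C)c1c(OC)cccc1OC)CC(=O)OC | intermediate
13 | (3S,4Z)-5-(tert-butyldimethylsilyloxy)-5-(2,6-dimethoxyphenyl)-N-methoxy-N,3-dimethylpent-4-enamide | C[C@H](/C=C(\O[Si](C)(C)C(C)(C)C)c1c(OC)cccc1OC)CC(=O)N(C)OC | intermediate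
14 | 2-bromo-3-methoxyphenol | COc1cccc(O)c1Br | starting material
15 | lithium 2-lithio-3-methoxyphenolate | [Li]Oc1cccc(OC)c1[Li] | intermediate
16 | (3S,4Z)-5-(tert-butyldimethylsilyloxy)-5-(2,6-dimethoxyphenyl)-1-(2-hydroxy-6-methoxyphenyl)-3-methylpent-4-en-1-one | C[C@H](/C=C(\O[Si](C)(C)C(C)(C)C)c1c(OC)cccc1OC)CC(=O)c1c(O)cccc1OC | intermediate
17 | 2-aryloxy-5-hydroxy-7-methoxy-1,4-naphthoquinone with the chain of 16 on ring A | C[C@H](/C=C(\O[Si](C)(C)C(C)(C)C)c1c(OC)cccc1OC)CC(=O)c1c(OC)cccc1OC1=CC(=O)c2c(O)cc(OC)cc2C1=O | intermediate
18 | (1-chloroethyl)trimethylsilane, racemic | CC(Cl)[Si](C)(C)C | starting material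
19 | [1-(trimethylsilyl)ethyl]magnesium chloride | CC([Mg]Cl)[Si](C)(C)C | intermediate
20 | quinol: 3-aryloxy-4,8-dihydroxy-6-methoxy-4-[1-(trimethylsilyl)ethyl]naphthalen-1(4H)-one, mixture at the quinol carbon and Ca | C[C@H](/C=C(\O[Si](C)(C)C(C)(C)C)c1c(OC)cccc1OC)CC(=O)c1c(OC)cccc1OC1=CC(=O)c2c(O)cc(OC)cc2C1(O)C(C)[Si](C)(C)C | intermediate
21 | para-quinone methide: 3-aryloxy-4-ethylidene-8-hydroxy-6-methoxynaphthalen-1(4H)-one, E and Z interconverting | C[C@H](/C=C(\O[Si](C)(C)C(C)(C)C)c1c(OC)cccc1OC)CC(=O)c1c(OC)cccc1OC1=CC(=O)c2c(O)cc(OC)cc2C1=CC | intermediate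
22 | formal (4+2) adduct: both new rings closed, Cc bears OTBS and ring E, naphthalene-1,8-diol core | C[C@H]1CC(=O)c2c(OC)cccc2Oc2cc(O)c3c4c2[C@H](C)[C@@H]1C(O[Si](C)(C)C(C)(C)C)(c1c(OC)cccc1OC)c4c(OC)cc3O | intermediate
23 | tetra-O-methyl ether of the target (ring A OMe, ring E 2 OMe, O3 Me) | C[C@H]1CC(=O)c2c(OC)cccc2Oc2cc(O)c3c4c2[C@H](C)[C@@H]1C(c1c(OC)cccc1OC)=C4C(OC)=CC3=O | intermediate
24 | CNP0225737.1 | C[C@H]1CC(=O)c2c(O)cccc2Oc2cc(O)c3c4c2[C@H](C)[C@@H]1C(c1c(O)cccc1O)=C4C(O)=CC3=O | target

## Step count

Total step count: 10. Longest linear sequence: 8 (steps 3 to 10, from 6 or 7).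

## Steps most likely to fail

**Step 9.**
- What may go wrong: the enol silane may be protodesilylated before the C-C bond forms. The quinone methide may oligomerise or tautomerise to the vinylnaphthol faster than the medium ring closes. The cascade may stall after the first bond, or facial selectivity may be poor.
- Fallback: it sets out from 20, comes back at 23, and splits the cascade into two known reactions with a checkpoint between them.
- First, 20 is added slowly to catalytic Sc(OTf)3 in CH2Cl2 at -78 °C. This is an acid Peterson elimination followed by Lewis-acid 1,6-addition of a silyl enol ether to a para-quinone methide.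
- The reaction is quenched cold with water, so that the ten-membered macrocyclic ketone F1 is isolated.
- The centre Cb of F1, now alpha to a ketone, can be equilibrated with DBU to the trans isomer.
- In a separate operation, Friedel-Crafts cyclodehydration with P2O5/MeSO3H closes ring C onto C4 and gives 23.

**Step 8.**
- What may go wrong: electron transfer from the secondary Grignard reagent may reduce the quinone. Conjugate addition, displacement of the aryloxy group, or attack at the chain ketone may also compete.
- Fallback: it sets out from 17, comes back at 23, and replaces carbonyl addition by cross-coupling.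
- Na2S2O4 in THF/water reduces 17 to the naphthalene-1,4,5-triol F2.
- PhNTf2 with K2CO3 (1 equiv) should triflate the hydroxyl on C5, the only one outside the O1/O8 peri hydrogen-bond pair, to give the monotriflate F3.
- Suzuki-Miyaura coupling with potassium vinyltrifluoroborate (PdCl2(dppf), K2CO3, THF/water) gives the 5-vinylnaphthalenediol F4.
- F4 is a tautomer of 21. Under the conditions of step 9 it is protonated at the vinyl CH2 to the same Ca cation and should close to 23.

**Step 10.**
- What may go wrong: the two unactivated ring E ethers may cleave incompletely. The quinone methide/vinylogous acid may be damaged by the Lewis acid and HBr, for instance by attack of a freed ring E hydroxyl on the O3-bearing carbon.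
- Fallback: it sets out from 20, comes back at 24, and deprotects before ring C exists.
- The cascade is stopped at ketone F1 as described above.
- BBr3 cleaves all four methyl ethers at this robust aryl ketone/naphthol stage to give the hexaphenolic macrocyclic ketone F5.
- Ring C is closed last with p-TsOH in degassed toluene/THF. The now planar, hydrogen-bonded 2,6-dihydroxyphenyl ketone condenses with C4 and loses water to give 24 directly.

## Further compounds

F1 | step 9 | ten-membered macrocyclic ketone (Ca-Cb bond formed, Cc still C=O, naphthalene-1,8-diol core) | C[C@H]1CC(=O)c2c(OC)cccc2Oc2cc(O)c3c(O)cc(OC)cc3c2[C@H](C)[C@@H]1C(=O)c1c(OC)cccc1OC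
F2 | step 8 | 2-aryloxy-7-methoxynaphthalene-1,4,5-triol | C[C@H](/C=C(\O[Si](C)(C)C(C)(C)C)c1c(OC)cccc1OC)CC(=O)c1c(OC)cccc1Oc1cc(O)c2c(O)cc(OC)cc2c1O
F3 | step 8 | monotriflate of F2 at the hydroxyl next to the aryloxy group | C[C@H](/C=C(\O[Si](C)(C)C(C)(C)C)c1c(OC)cccc1OC)CC(=O)c1c(OC)cccc1Oc1cc(O)c2c(O)cc(OC)cc2c1OS(=O)(=O)C(F)(F)F
F4 | step 8 | 5-vinylnaphthalenediol (tautomer of 21) | C[C@H](/C=C(\O[Si](C)(C)C(C)(C)C)c1c(OC)cccc1OC)CC(=O)c1c(OC)cccc1Oc1cc(O)c2c(O)cc(OC)cc2c1C=C
F5 | step 10 | hexaphenolic macrocyclic ketone | C[C@H]1CC(=O)c2c(O)cccc2Oc2cc(O)c3c(O)cc(O)cc3c2[C@H](C)[C@@H]1C(=O)c1c(O)cccc1O
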